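**Retrosynthetic overview**
- Target (2S,4R, 2,4-cis) ⇒ racemic 2-heptadecyl-chromane-4,5-dione by one ketoreductase-like step: asymmetric transfer hydrogenation run as a dynamic kinetic resolution. The pyran ring opens and recloses (retro-oxa-Michael/oxa-Michael through the achiral enoyl triketone), so C2 and C4 are both fixed in the reduction.
- Racemic chromanedione ⇒ 2-(3-hydroxyicosanoyl)cyclohexane-1,3-dione by acid cyclodehydration, the polyketide-type closure of the pyran ring by the β-triketone enol oxygen.
- β-Hydroxyacyl triketone ⇒ 2-acetylcyclohexane-1,3-dione + octadecanal by dianion aldol addition.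
- Ring order: the carbocycle (ring A) is bought as the β-triketone; the pyran (ring B) is closed second and kept reversible; both stereocentres are set last.

Assumption: the biosynthesis is taken as a 2-(3-oxygenated acyl)cyclohexane-1,3-dione polyketide whose enol oxygen closes the pyran ring, followed by ketoreduction at C4; the SMILES is read as (2S,4R), with heptadecyl and hydroxyl cis.

**Route**

Step 1
Reactants: 1 2-acetylcyclohexane-1,3-dione; 2 octadecanal
Product: 5 racemic 2-(3-hydroxyicosanoyl)cyclohexane-1,3-dione, via dilithium dianion 3 (not isolated), via dilithium aldolate 4 (not isolated)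
Conditions: 1 (1.2 equiv), LiN(iPr)2 (LDA, 2.5 equiv), THF, −78 → 0 °C; then 2 (1.0 equiv) in THF, −78 → −30 °C; 1 M HCl, 0 °C
Reagents that add atoms: none
Why: The second equivalent of amide base deprotonates the acetyl methyl of the lithium triketonate, and the dianion reacts with the aldehyde at this most basic terminal carbon (Hauser-type dianion aldol addition, as with acetylacetone or 3-acetyltetramic acid dianions); the carbinol centre is deliberately made racemic because step 3 equilibrates it.

Step 2
Reactants: 5 racemic 2-(3-hydroxyicosanoyl)cyclohexane-1,3-dione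
Product: 7 racemic 2-heptadecyl-2,3,7,8-tetrahydro-4H-chromene-4,5(6H)-dione, via bicyclic hemiketal 6 (not isolated)
Conditions: TsOH·H2O (10 mol %), PhMe, 80 °C, 4 Å MS
Reagents that add atoms: none
Why: Acid-catalysed cyclodehydration of a δ-hydroxy-β-dicarbonyl to a 2,3-dihydro-4H-pyran-4-one: the side-chain hydroxyl adds 6-exo to one of the two equivalent ring carbonyls and the hemiketal loses water to give the doubly conjugated enol ether, mirroring the presumed biosynthetic closure of the pyran ring; C2 remains racemic.

Step 3
Reactants: 7 racemic 2-heptadecyl-2,3,7,8-tetrahydro-4H-chromene-4,5(6H)-dione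
Product: 10 (2S,4R)-2-heptadecyl-4-hydroxy-2,3,4,6,7,8-hexahydro-5H-chromen-5-one, via open enoyl triketone 8 (not isolated), via (S)-chromanedione 9 (not isolated)
Conditions: RuCl[(R,R)-TsDPEN](p-cymene) (2 mol %), HCO2H/Et3N 5:2 (5 equiv HCO2H), EtOAc, 40 °C, N2 sweep; quench into aq. NaHCO3
Reagents that add atoms: none
Why: Proposed new method: in the formic acid/formate buffer the C3–H next to the C4 ketone is removed and the ring oxygen leaves as the enolate of a β-triketone (conjugate acid pKa about 4, a far better leaving group than the phenoxide of a chromanone) in an E1cB retro-oxa-Michael step, giving achiral 8, which stays protonated at this acidity and recloses by 6-endo oxa-Michael addition to either enantiomer of 7, while the (R,R)-configured Ru–H/N–H catalyst reduces only 9 at the C4 carbonyl (expected to be the more electrophilic one because of the β-oxygen at C2) from the face that gives 4R, which for 9 is also the axial, substrate-preferred trajectory leading to the 2,4-cis alcohol, so C2 (S) and C4 (R) are set together, and 10, which has no acidic C3–H next to a ketone and keeps only a plain vinylogous ester carbonyl at C5, can neither reopen nor be reduced further; closest known reaction type: Noyori–Ikariya asymmetric transfer hydrogenation of 2-substituted chroman-4-ones to cis-chroman-4-ols as a dynamic kinetic resolution driven by elimination and re-addition of the ring oxygen.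

**Compound list**

1 | 2-acetylcyclohexane-1,3-dione (drawn as its enol) | CC(=O)C1=C(O)CCCC1=O | starting material
2 | octadecanal | CCCCCCCCCCCCCCCCCC=O | starting material
3 | dilithium dianion of 2-acetylcyclohexane-1,3-dione (ring enolate plus acetyl enolate) | [Li+].[Li+].C=C([O-])C1=C([O-])CCCC1=O | intermediate (not isolated)
4 | dilithium salt of the aldol adduct (ring enolate plus side-chain alkoxide), racemic | [Li+].[Li+].CCCCCCCCCCCCCCCCCC([O-])CC(=O)C1=C([O-])CCCC1=O | intermediate (not isolated)
5 | racemic 2-(3-hydroxyicosanoyl)cyclohexane-1,3-dione (enol form) | CCCCCCCCCCCCCCCCCC(O)CC(=O)C1=C(O)CCCC1=O | intermediate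
6 | bicyclic hemiketal, 2-heptadecyl-8a-hydroxyoctahydrochromene-4,5-dione (diastereomer mixture, racemic) | CCCCCCCCCCCCCCCCCC1CC(=O)C2C(=O)CCCC2(O)O1 | intermediate (not isolated)
7 | racemic 2-heptadecyl-2,3,7,8-tetrahydro-4H-chromene-4,5(6H)-dione | CCCCCCCCCCCCCCCCCC1CC(=O)C2=C(CCCC2=O)O1 | intermediate
8 | (E)-2-(icos-2-enoyl)cyclohexane-1,3-dione (enol form, achiral) | CCCCCCCCCCCCCCCCC/C=C/C(=O)C1=C(O)CCCC1=O | intermediate (not isolated)
9 | (S)-2-heptadecyl-2,3,7,8-tetrahydro-4H-chromene-4,5(6H)-dione | CCCCCCCCCCCCCCCCC[C@H]1CC(=O)C2=C(CCCC2=O)O1 | intermediate (not isolated)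
10 | (2S,4R)-2-heptadecyl-4-hydroxy-2,3,4,6,7,8-hexahydro-5H-chromen-5-one | CCCCCCCCCCCCCCCCC[C@H]1C[C@@H](O)C2=C(CCCC2=O)O1 | target

**Totals**

Total step count: 3. Longest linear sequence: 3 steps (1 + 2 → 5 → 7 → 10).

**Steps most likely to fail, with fallbacks**

Step 3 (highest risk). Three things can go wrong:
- Ring opening/reclosure through 8 may be slower than reduction of the mismatched enantiomer, or the material may park as open 8 or its anion if too much free amine is present.
- Ru–H may reduce C5 instead of C4, or reduce the C=C of 8 by conjugate addition.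
- The allylic C4 hydroxyl of 10 may epimerise or eliminate in the acidic medium.

Fallback: it sets out from compound 7. Luche reduction (NaBH4, CeCl3·7H2O, MeOH, −78 °C; axial hydride delivery as with 2-substituted dihydropyran-4-ones) gives racemic cis-2-heptadecyl-4-hydroxy-2,3,4,6,7,8-hexahydro-5H-chromen-5-one F1. Immobilised Candida antarctica lipase B with vinyl acetate in MTBE at 30 °C acetylates the 4R enantiomer (Kazlauskas rule, ring-fusion carbon as the large group) to give (2S,4R)-2-heptadecyl-5-oxo-3,4,5,6,7,8-hexahydro-2H-chromen-4-yl acetate F2. This leaves (2R,4S)-2-heptadecyl-4-hydroxy-2,3,4,6,7,8-hexahydro-5H-chromen-5-one F3, which is separated by chromatography. K2CO3 in MeOH at 0 °C removes the acetyl group of F2, and the route is back at compound 10 (at most 50 % of the material).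

Step 1. The second deprotonation may occur in the ring (C4/C6) instead of at the acetyl methyl. The dilithium salt and the C18 aldehyde are poorly soluble at low temperature, and the aldolate can revert.

Fallback: it sets out from compound 2 and forms the ring-carbon-to-acyl bond instead of the methyl-to-aldehyde bond. Doebner–Knoevenagel condensation with malonic acid (OC(=O)CC(=O)O; pyridine, piperidine cat., 90 °C) gives 2-octadecylidenemalonic acid F4, which decarboxylates in the flask to (E)-icos-2-enoic acid F5. DCC with catalytic DMAP and cyclohexane-1,3-dione (O=C1CCCC(=O)C1) in CH2Cl2 gives the enol ester 3-oxocyclohex-1-en-1-yl (E)-icos-2-enoate F6. More DMAP (1 equiv, rt) moves the acyl group from O to C, and the route is back at compound 8. Compound 8 closes to 7 under the acid of step 2 (oxa-Michael addition) or is fed as such into step 3, so compound 5 is bypassed.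

Step 2. Hot acid may cause retro-aldol cleavage of 5, or give elimination without clean closure. A mixture of 7 and 8 is harmless, since step 3 equilibrates them.

Fallback: it sets out from compound 5 and comes back at compound 7 by intramolecular Mitsunobu etherification (PPh3, DIAD, THF, 0 °C → rt). The acidic triketone enol (pKa about 4) is the nucleophile and displaces the activated secondary hydroxyl in an SN2 ring closure, so the O1–C2 bond is formed at the carbinol carbon instead of at the ring carbonyl. This path makes no compound outside the list (none F0).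

**Further compounds**

F1 | step 3 | racemic cis-2-heptadecyl-4-hydroxy-2,3,4,6,7,8-hexahydro-5H-chromen-5-one (one enantiomer drawn; equal parts 2S,4R and 2R,4S) | CCCCCCCCCCCCCCCCC[C@H]1C[C@@H](O)C2=C(CCCC2=O)O1
F2 | step 3 | (2S,4R)-2-heptadecyl-5-oxo-3,4,5,6,7,8-hexahydro-2H-chromen-4-yl acetate | CCCCCCCCCCCCCCCCC[C@H]1C[C@@H](OC(C)=O)C2=C(CCCC2=O)O1
F3 | step 3 | (2R,4S)-2-heptadecyl-4-hydroxy-2,3,4,6,7,8-hexahydro-5H-chromen-5-one | CCCCCCCCCCCCCCCCC[C@@H]1C[C@H](O)C2=C(CCCC2=O)O1
F4 | step 1 | 2-octadecylidenemalonic acid | CCCCCCCCCCCCCCCCCC=C(C(=O)O)C(=O)O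
F5 | step 1 | (E)-icos-2-enoic acid | CCCCCCCCCCCCCCCCC/C=C/C(=O)O
F6 | step 1 | 3-oxocyclohex-1-en-1-yl (E)-icos-2-enoate | CCCCCCCCCCCCCCCCC/C=C/C(=O)OC1=CC(=O)CCC1
F0 | step 2 | none | none
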